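**Assumption:** 4-bromobut-1-yne and methacrolein are bought. The (2S,5S)-imidazolidinone is taken to give the natural antipode; its mirror-image catalyst would be used if the opposite enantiomer forms.

## Retrosynthetic overview
- The C19 acid comes from Pinnick oxidation of the hindered axial C19 aldehyde. The C8(17) exocyclic methylene and the 15-OAc are already in place at that stage.
- Rings A and B form in one radical cascade. A primary radical adds to methacrolein (C2–C3), the resulting tertiary α-formyl radical closes ring A (6-endo, C4–C5), the tertiary C10 radical closes ring B (6-endo, C9–C10), and HAT termination from the C8 methyl gives the exocyclic alkene.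
- The all-E trienyl iodide cascade precursor comes from two Negishi couplings of one E-vinyl iodide building block with alkylzincs.
- All three trisubstituted E-alkenes come from Zr-catalysed carboalumination of 4-bromobutyne (ZACA).

## Route

**Step 1**
Reactants: 1, 4-bromobut-1-yne
Product: 2, (E)-4-bromo-1-iodo-2-methylbut-1-ene
Conditions: Me3Al, cat. Cp2ZrCl2, ClCH2CH2Cl, 0 °C → rt; then I2, THF, −30 °C
Reagents that add atoms: Me3Al (C[Al](C)C); I2 (II)
Why: Negishi Zr-catalysed carboalumination adds Me and Al syn across the terminal alkyne, and iodinolysis retains geometry, so the trisubstituted vinyl iodide is E.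

**Step 2**
Reactants: 1
Product: 3, (E)-5-bromo-3-methylpent-2-en-1-ol
Conditions: Me3Al, cat. Cp2ZrCl2, ClCH2CH2Cl, 0 °C → rt; then n-BuLi, THF, −78 °C; then gaseous CH2O (from (CH2O)n), −78 °C → rt
Reagents that add atoms: Me3Al (C[Al](C)C); formaldehyde (C=O)
Why: The same syn-carboalumination gives the E-alkenylaluminate, which adds to CH2O with retention (carboalumination–hydroxymethylation). This fixes the future C13=C14 E-alkene and the C15 oxygen.

**Step 3**
Reactants: 3
Product: 4, (E)-5-bromo-3-methylpent-2-en-1-yl acetate
Conditions: Ac2O, Et3N, cat. DMAP, CH2Cl2, 0 °C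
Reagents that add atoms: acetic anhydride (CC(=O)OC(C)=O)
Why: Simple acylation installs the target's C15 acetate; the alkyl bromide is untouched.

**Step 4**
Reactants: 2
Product: 5, (E)-1,4-diiodo-2-methylbut-1-ene
Conditions: NaI, acetone, 50 °C, dark
Reagents that add atoms: sodium iodide ([Na+].[I-])
Why: Finkelstein SN2 exchanges only the primary homoallylic bromide, and the vinyl iodide is inert. The primary iodide is the radical precursor needed in step 7.

**Step 5**
Reactants: 4 (as its alkylzinc) and 2
Product: 6, (2E,6E)-9-bromo-3,7-dimethylnona-2,6-dien-1-yl acetate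
Conditions: (a) Zn dust, LiCl, cat. TMSCl/BrCH2CH2Br, THF, 50 °C, then cannula off excess Zn; (b) 2, Pd(PPh3)4 (5 mol %), THF, 25 °C
Reagents that add atoms: none
Why: Knochel zinc insertion tolerates the allylic acetate and alkene. Negishi coupling of the primary alkylzinc with the vinyl iodide (C11–C9 bond) retains the E geometry, and the alkyl bromide is untouched.

**Step 6**
Reactants: 6 (as its alkylzinc) and 5
Product: 7, (2E,6E,10E)-13-iodo-3,7,11-trimethyltrideca-2,6,10-trien-1-yl acetate
Conditions: (a) Zn, LiCl, cat. TMSCl, THF, 50 °C; (b) 5, Pd(PPh3)4 (5 mol %), THF, 25 °C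
Reagents that add atoms: none
Why: Second Negishi coupling (C6–C5 bond). The vinyl iodide is much more reactive than the alkyl iodide toward Pd(0), giving the all-E trienyl iodide with the C2 radical handle.

**Step 7**
Reactants: 7 and 8, methacrolein
Product: 9, 15-acetoxy-labda-8(17),13E-dien-19-al
Conditions: 8 (3 equiv, syringe pump), (2S,5S)-5-benzyl-2-tert-butyl-3-methylimidazolidin-4-one·TFA (20 mol %), [Ir(ppy)2(dtbbpy)]PF6 (1 mol %), Co(dmgH)2pyCl (2 mol %), i-Pr2NEt (2.5 equiv), MeCN/H2O 40:1, 455 nm LEDs, 20 °C
Reagents that add atoms: none
Why: Proposed new method: an α-aminoalkyl radical from i-Pr2NEt abstracts I from 7 (XAT) to give the primary C2 radical, which adds to the β-carbon of the methacrolein iminium. The resulting electrophilic tertiary α-iminium radical closes ring A onto C5 (6-endo, favoured by the C10 methyl), the tertiary C10 radical closes ring B onto C9 (6-endo), and cobaloxime removes an H from the accessible C17 methyl to give the exocyclic alkene. Hydrolysis releases the aldehyde. The closest known reactions are Snider-type Mn(III)/Cu(II) radical polyene cyclisation, photo-organocatalytic radical addition to iminium ions, and cobaloxime dehydrogenative termination. The all-E alkenes force chair–chair folding, which sets 5α-H, 10β-CH3 and 9α-H (trans-decalin, C9 side chain equatorial). The planar C4 formyl/iminium group is smaller than methyl in the axial position, so it is axial and β, cis to C20. The benzyl arm of the catalyst shields one face of the C4 radical, which sets the absolute configuration of the whole cascade.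

**Step 8**
Reactants: 9
Product: 10, 15-acetoxyisocupressic acid
Conditions: NaClO2, NaH2PO4, 2-methyl-2-butene, t-BuOH/H2O, 0 °C → rt
Reagents that add atoms: sodium chlorite ([Na+].[O-]Cl=O)
Why: Pinnick oxidation converts the quaternary C4 aldehyde (no α-H, so no epimerisation) to the acid. The scavenger protects the alkenes, and the acetate and all stereocentres are untouched.

## Compound list
1 | 4-bromobut-1-yne | C#CCCBr | starting material
2 | (E)-4-bromo-1-iodo-2-methylbut-1-ene | BrCC/C(C)=C/I | intermediate
3 | (E)-5-bromo-3-methylpent-2-en-1-ol | BrCC/C(C)=C/CO | intermediate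
4 | (E)-5-bromo-3-methylpent-2-en-1-yl acetate | BrCC/C(C)=C/COC(C)=O | intermediate
5 | (E)-1,4-diiodo-2-methylbut-1-ene | ICC/C(C)=C/I | intermediate
6 | (2E,6E)-9-bromo-3,7-dimethylnona-2,6-dien-1-yl acetate | BrCC/C(C)=C/CC/C(C)=C/COC(C)=O | intermediate
7 | (2E,6E,10E)-13-iodo-3,7,11-trimethyltrideca-2,6,10-trien-1-yl acetate | ICC/C(C)=C/CC/C(C)=C/CC/C(C)=C/COC(C)=O | intermediate
8 | methacrolein | C=C(C)C=O | starting material
9 | 15-acetoxy-labda-8(17),13E-dien-19-al | C=C1CC[C@@H]2[C@](C)(CCC[C@]2(C)C=O)[C@H]1CC/C(C)=C/COC(C)=O | intermediate
10 | 15-acetoxyisocupressic acid | C=C1CC[C@@H]2[C@](C)(CCC[C@]2(C)C(=O)O)[C@H]1CC/C(C)=C/COC(C)=O | target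

## Totals
Total steps: 8. Longest linear sequence: 6 (1 → 3 → 4 → 6 → 7 → 9 → 10).

## Three steps most likely to fail
1. **Step 7 (cascade).** Reduction of the iminium radical cation before it cyclises, premature Co trapping at C10, Co–H isomerisation of the exocyclic alkene, low ee, or the C4 epimer forming.
   - Fallback: use a covalent auxiliary, (S)-N-methacryloyl-4-benzyloxazolidin-2-one with MgBr2 chelation and the same Co/photoredox termination. Separate the diastereomers on silica, cleave the imide with LiOOH, and re-acetylate. Alternatively run the cascade racemic without the amine and resolve the final acid.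
2. **Steps 5 and 6 (Negishi).** Pd(0) could ionise the allylic acetate (π-allyl formation) and consume the alkylzinc, and the alkyl iodide in 5 could undergo I/Zn exchange.
   - Fallback: carry the C15 oxygen as a TBS ether, couple with Fe- or Ni-catalysed Kumada/Negishi conditions, and add TBAF then Ac2O at the end.
3. **Step 2 (carboalumination–hydroxymethylation).** The aluminate may react poorly with CH2O, or the alkyl bromide may interfere.
   - Fallback: make 3 from 5-chloropentan-2-one by HWE olefination, then DIBAL reduction to the diol-type allylic alcohol. Separate the E isomer, then use NaI exchange in place of the bromide.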